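Ring B is numbered C1 (quaternary), C2 (CH), C3 (alkylidene), C4, C5, C6 (carbinol). The 3-hydroxypropyl arm on C2 and the hydroxyl on C6 are cis-1,3, so they are read as the two ends of a ketone bridge C2–C7–C8–C9(=O)–C6 that Baeyer–Villiger oxidation and reduction later unzip. The ring then is the product of a type 2 intramolecular Diels–Alder reaction: an acyclic trienone, a tetrasubstituted diene C1=C2–C3=C4 whose C2 carries a CH2–CH(OBn)–CO–C(CH3)=CH2 arm, closes C4–C5 and C6–C1 in one operation and sets both quaternary centres. The C8 benzyloxy stereocentre fixes the face and is then removed; the bridgehead alkene steers C2–H and the enal geometry.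

Key step: step 11

Remark: 1, 4, 5, 13, 14, 33 and (+)-MIB are taken as purchasable; C7–C8–C9 are the three carbons of the arm on C2 (C9 is the bridge carbonyl and ends as CH2OH) and C10 is the exocyclic carbon that ends as the enal α-carbon.

Step 1
Reactants: 1 (S)-but-3-yn-2-ol
Product: 2 (S)-triethyl(but-3-yn-2-yloxy)silane
Conditions: Et3SiCl, imidazole, CH2Cl2, 0 °C
Reagents that add atoms: chlorotriethylsilane, CC[Si](Cl)(CC)CC
Why: Silylation of the secondary alcohol; the purchased (S) centre (C10) is not touched.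

Step 2
Reactants: 2 (S)-triethyl(but-3-yn-2-yloxy)silane
Product: 3 (S)-triethyl{[3-(4,4,5,5-tetramethyl-1,3,2-dioxaborolan-2-yl)but-3-en-2-yl]oxy}silane
Conditions: B2pin2, CuCl (5 mol %), SIMes·HCl (5 mol %), NaOt-Bu (10 mol %), MeOH, THF, −15 °C → rt
Reagents that add atoms: bis(pinacolato)diboron, CC1(C)OB(OC1(C)C)B1OC(C)(C)C(C)(C)O1
Why: Carbene–copper-catalysed protoboration of a terminal alkyne; with an N-aryl carbene and a propargylic oxygen the boryl group goes to the internal carbon, which should give the 1,1-disubstituted alkenylboronate (C3 with C4 and C10).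

Step 3
Reactants: 4 1-[(3-bromopropoxy)methyl]-4-methoxybenzene; 5 ethyl but-2-ynoate
Product: 9 ethyl (2Z)-2-iodo-6-[(4-methoxybenzyl)oxy]-3-methylhex-2-enoate, via Grignard reagent 6 (not isolated), via alkylcopper 7 (not isolated), via alkenylcopper 8 (not isolated)
Conditions: Mg, THF, rt; CuBr·SMe2, THF, −40 °C; 5, −78 °C; I2, THF, −78 °C
Reagents that add atoms: iodine, II
Why: syn-Carbocupration of the alkynoate puts the chain on C1 cis to copper, and iodinolysis of the configurationally stable α-cuprio ester at −78 °C goes with retention, so the tetrasubstituted C1=C2 bond is formed with iodine cis to the chain and the ester carbon (C7) cis to CH3.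

Step 4
Reactants: 9 ethyl (2Z)-2-iodo-6-[(4-methoxybenzyl)oxy]-3-methylhex-2-enoate; 3 (S)-triethyl{[3-(4,4,5,5-tetramethyl-1,3,2-dioxaborolan-2-yl)but-3-en-2-yl]oxy}silane
Product: 10 ethyl (2E)-6-[(4-methoxybenzyl)oxy]-3-methyl-2-[(3S)-3-(triethylsilyloxy)but-1-en-2-yl]hex-2-enoate
Conditions: Pd(OAc)2 (5 mol %), SPhos (10 mol %), K3PO4, THF/H2O, 50 °C
Reagents that add atoms: none
Why: Suzuki–Miyaura coupling joins C2 to C3 with retention at both alkenyl carbons; a bulky biarylphosphine is used for the hindered α-iodo enoate.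

Step 5
Reactants: 10 ethyl (2E)-6-[(4-methoxybenzyl)oxy]-3-methyl-2-[(3S)-3-(triethylsilyloxy)but-1-en-2-yl]hex-2-enoate
Product: 11 (2E)-6-[(4-methoxybenzyl)oxy]-3-methyl-2-[(3S)-3-(triethylsilyloxy)but-1-en-2-yl]hex-2-en-1-ol
Conditions: i-Bu2AlH, CH2Cl2, −78 → −20 °C
Reagents that add atoms: none
Why: 1,2-Reduction of the conjugated ester to the primary allylic alcohol (C7); the silyl and benzyl ethers are inert.

Step 6
Reactants: 11 (2E)-6-[(4-methoxybenzyl)oxy]-3-methyl-2-[(3S)-3-(triethylsilyloxy)but-1-en-2-yl]hex-2-en-1-ol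
Product: 12 (2E)-1-bromo-6-[(4-methoxybenzyl)oxy]-3-methyl-2-[(3S)-3-(triethylsilyloxy)but-1-en-2-yl]hex-2-ene
Conditions: CBr4, PPh3, 2,6-lutidine, CH2Cl2, −30 → 0 °C
Reagents that add atoms: carbon tetrabromide, BrC(Br)(Br)Br
Why: Appel reaction: SN2 displacement at the primary allylic carbon under buffered conditions keeps the silyl ether and the alkene geometry.

Step 7
Reactants: 13 (R)-4-benzyloxazolidin-2-one; 14 (benzyloxy)acetyl chloride
Product: 15 (R)-4-benzyl-3-[(benzyloxy)acetyl]oxazolidin-2-one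
Conditions: Et3N, DMAP (cat.), CH2Cl2, 0 °C → rt
Reagents that add atoms: none
Why: N-Acylation of the oxazolidinone by the acid chloride under DMAP catalysis.

Step 8
Reactants: 15 (R)-4-benzyl-3-[(benzyloxy)acetyl]oxazolidin-2-one; 12 (2E)-1-bromo-6-[(4-methoxybenzyl)oxy]-3-methyl-2-[(3S)-3-(triethylsilyloxy)but-1-en-2-yl]hex-2-ene
Product: 17 (4R)-4-benzyl-3-{(2S,4Z)-2-(benzyloxy)-8-[(4-methoxybenzyl)oxy]-5-methyl-4-[(3S)-3-(triethylsilyloxy)but-1-en-2-yl]oct-4-enoyl}oxazolidin-2-one, via sodium enolate 16 (not isolated)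
Conditions: NaN(SiMe3)2, THF, −78 °C; then 12, −78 → −45 °C
Reagents that add atoms: none
Why: Oxazolidinone glycolate alkylation: the chelated (Z)-sodium enolate is alkylated by the allylic bromide on the face away from the benzyl group of the (R)-auxiliary, which should set C8 as (S).

Step 9
Reactants: 17 (4R)-4-benzyl-3-{(2S,4Z)-2-(benzyloxy)-8-[(4-methoxybenzyl)oxy]-5-methyl-4-[(3S)-3-(triethylsilyloxy)but-1-en-2-yl]oct-4-enoyl}oxazolidin-2-one
Product: 18 (2S,4Z)-2-(benzyloxy)-N-methoxy-8-[(4-methoxybenzyl)oxy]-N,5-dimethyl-4-[(3S)-3-(triethylsilyloxy)but-1-en-2-yl]oct-4-enamide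
Conditions: MeNHOMe·HCl, AlMe3, CH2Cl2, 0 °C → rt
Reagents that add atoms: N,O-dimethylhydroxylamine hydrochloride, CNOC.Cl
Why: Aluminium amide transamidation (Weinreb amide formation) at the exocyclic carbonyl releases the auxiliary 13 for re-use and does not epimerise C8.

Step 10
Reactants: 18 (2S,4Z)-2-(benzyloxy)-N-methoxy-8-[(4-methoxybenzyl)oxy]-N,5-dimethyl-4-[(3S)-3-(triethylsilyloxy)but-1-en-2-yl]oct-4-enamide
Product: 19 (4S,6Z)-4-(benzyloxy)-10-[(4-methoxybenzyl)oxy]-2,7-dimethyl-6-[(3S)-3-(triethylsilyloxy)but-1-en-2-yl]deca-1,6-dien-3-one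
Conditions: CH2=C(CH3)MgBr, THF, −20 → 0 °C; cold aq. NH4Cl
Reagents that add atoms: isopropenylmagnesium bromide, C=C(C)[Mg]Br
Why: Weinreb ketone synthesis: the chelated tetrahedral adduct survives until the cold quench, so the Grignard reagent adds once and gives the enone that holds C9, C6 and C5.

Step 11
Reactants: 19 (4S,6Z)-4-(benzyloxy)-10-[(4-methoxybenzyl)oxy]-2,7-dimethyl-6-[(3S)-3-(triethylsilyloxy)but-1-en-2-yl]deca-1,6-dien-3-one
Product: 20 (5S,7S,9S)-7-(benzyloxy)-9-{3-[(4-methoxybenzyl)oxy]propyl}-5,9-dimethyl-2-[(1S)-1-(triethylsilyloxy)ethyl]bicyclo[3.3.1]non-1-en-6-one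
Conditions: MeAlCl2 (1.2 equiv), CH2Cl2, −78 → −20 °C
Reagents that add atoms: none
Why: Lewis-acid-promoted type 2 intramolecular Diels–Alder reaction: MeAlCl2 binds the enone carbonyl (and the neighbouring benzyloxy oxygen), and the electron-poor C5=C6 bond adds suprafacially across the s-cis diene C1=C2–C3=C4 in a concerted, asynchronous [4+2] process in which C4–C5 bonding leads and C6–C1 follows. The closest known reaction type is the Lewis-acid-catalysed cyclisation of 2-substituted dienes joined through a three-atom tether to an enone, which gives bicyclo[3.3.1]non-1-enes. Two rings close: ring B (C1–C6) by the [4+2] cycloaddition, and the temporary six-membered ketone ring C1–C2–C7–C8–C9–C6 as a consequence of the C6–C1 bond, the short tether on C2 allowing only the bridged (meta) mode so that C6 and not C5 bonds to C1. C1 and C6 arise from suprafacial addition to the geometrically defined tetrasubstituted C1=C2 bond (the CH3 cis to C7 ends syn to the bridge, the oxypropyl chain anti) with the carbonyl necessarily endo, and the absolute sense comes from the C8 benzyloxy stereocentre, which should sit exo on the forming bridge (pseudo-equatorial and nearly eclipsed with the complexed C=O) because the endo position runs into C4–C5. The step needs regio-, diastereo- and facial selectivity: the first two are enforced by the tether and the alkene geometry, the third by C8. The strained bridgehead alkene C2=C3 that results is what later drives hydride delivery to C2.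

Step 12
Reactants: 20 (5S,7S,9S)-7-(benzyloxy)-9-{3-[(4-methoxybenzyl)oxy]propyl}-5,9-dimethyl-2-[(1S)-1-(triethylsilyloxy)ethyl]bicyclo[3.3.1]non-1-en-6-one
Product: 21 (5S,9S)-9-{3-[(4-methoxybenzyl)oxy]propyl}-5,9-dimethyl-2-[(1S)-1-(triethylsilyloxy)ethyl]bicyclo[3.3.1]non-1-en-6-one
Conditions: SmI2, HMPA, THF/MeOH, −78 °C
Reagents that add atoms: none
Why: Reductive cleavage of an α-alkoxy ketone: SmI2 forms the ketyl, the C8–O bond is expelled and the samarium enolate is protonated, which removes the controller without touching C1 or C6.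

Step 13
Reactants: 21 (5S,9S)-9-{3-[(4-methoxybenzyl)oxy]propyl}-5,9-dimethyl-2-[(1S)-1-(triethylsilyloxy)ethyl]bicyclo[3.3.1]non-1-en-6-one
Product: 23 (5S,9S)-2-acetyl-9-{3-[(4-methoxybenzyl)oxy]propyl}-5,9-dimethylbicyclo[3.3.1]non-1-en-6-one, via allylic alcohol 22 (not isolated)
Conditions: IBX (2-iodoxybenzoic acid), DMSO, rt
Reagents that add atoms: none
Why: IBX in DMSO cleaves the triethylsilyl ether and oxidises the freed allylic alcohol in the same flask, which erases the auxiliary C10 centre and gives the bridgehead enone.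

Step 14
Reactants: 23 (5S,9S)-2-acetyl-9-{3-[(4-methoxybenzyl)oxy]propyl}-5,9-dimethylbicyclo[3.3.1]non-1-en-6-one
Product: 25 (Z)-1-[(1S,5S,9S)-9-{3-[(4-methoxybenzyl)oxy]propyl}-5,9-dimethyl-6-oxobicyclo[3.3.1]nonan-2-ylidene]ethyl nonafluorobutane-1-sulfonate, via silyl enol ether 24 (not isolated)
Conditions: [(Ph3P)CuH]6 (5 mol %), PhMe2SiH, toluene, rt; then C4F9SO2F, Bu4NF (10 mol %), THF, 0 °C
Reagents that add atoms: nonafluorobutane-1-sulfonyl fluoride, O=S(=O)(F)C(F)(F)C(F)(F)C(F)(F)C(F)(F)F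
Why: Copper hydride 1,4-hydrosilylation of the strained enone goes through the s-cis conformer (the s-trans form would push the acetyl CH3 against C7 by A(1,3) strain), hydride reaching only the exo face of the bridgehead C2 (which fixes C2) and giving the (Z)-silyl enol ether with oxygen on the C2 side, which fluoride-catalysed O-sulfonylation should convert with retention into the alkenyl nonaflate.

Step 15
Reactants: 25 (Z)-1-[(1S,5S,9S)-9-{3-[(4-methoxybenzyl)oxy]propyl}-5,9-dimethyl-6-oxobicyclo[3.3.1]nonan-2-ylidene]ethyl nonafluorobutane-1-sulfonate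
Product: 26 bridged seven-membered lactone of 25 (oxygen inserted between C9 and C6; C1, C2, C6 and the alkenyl nonaflate unchanged)
Conditions: mCPBA, NaHCO3, CH2Cl2, rt
Reagents that add atoms: 3-chloroperoxybenzoic acid, OOC(=O)c1cccc(Cl)c1
Why: Baeyer–Villiger oxidation: the tertiary C6 migrates in preference to the C8 methylene and with retention, so oxygen is placed on C6 cis to the C2 arm, and the electron-poor alkenyl sulfonate is not epoxidised.

Step 16
Reactants: 26 bridged seven-membered lactone with the (Z)-alkenyl nonaflate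
Product: 27 bridged lactone methyl (Z)-enoate (nonaflate of 26 replaced by CO2CH3; ester carbon cis to C2)
Conditions: CO (1 atm), Pd(OAc)2 (10 mol %), Ph2P(CH2)3PPh2, Et3N, MeOH/DMF, 60 °C
Reagents that add atoms: carbon monoxide, [C-]#[O+]; methanol, CO
Why: Palladium-catalysed methoxycarbonylation of the alkenyl nonaflate (oxidative addition, CO insertion, methanolysis) proceeds with retention of the alkene geometry, so the new carbon ends cis to C2.

Step 17
Reactants: 27 bridged lactone methyl (Z)-enoate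
Product: 28 (1S,2S,3R,4Z)-4-(1-hydroxypropan-2-ylidene)-3-(3-hydroxypropyl)-2-{3-[(4-methoxybenzyl)oxy]propyl}-1,2-dimethylcyclohexan-1-ol
Conditions: LiAlH4, THF, 0 °C
Reagents that add atoms: none
Why: Hydride reduction opens the lactone to the C6 tertiary alcohol and the C9 primary alcohol and reduces the enoate 1,2 to the allylic alcohol; no stereocentre is touched.

Step 18
Reactants: 28 (1S,2S,3R,4Z)-4-(1-hydroxypropan-2-ylidene)-3-(3-hydroxypropyl)-2-{3-[(4-methoxybenzyl)oxy]propyl}-1,2-dimethylcyclohexan-1-ol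
Product: 29 tris(triethylsilyl) ether of 28 (both primary hydroxyls and the tertiary hydroxyl silylated)
Conditions: Et3SiOTf, 2,6-lutidine, CH2Cl2, −78 → 0 °C
Reagents that add atoms: triethylsilyl trifluoromethanesulfonate, CC[Si](CC)(CC)OS(=O)(=O)C(F)(F)F
Why: The silyl triflate silylates both primary hydroxyls and the hindered tertiary one, so that no free OH is left for the organozinc step and for the later acetylation.

Step 19
Reactants: 29 tris(triethylsilyl) ether of 28
Product: 30 primary alcohol (29 without the 4-methoxybenzyl group; free CH2OH at the end of the C1 chain)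
Conditions: DDQ, CH2Cl2/pH 7 buffer, 0 °C
Reagents that add atoms: none
Why: Oxidative cleavage of the 4-methoxybenzyl ether by DDQ via the benzylic oxocarbenium ion; the buffered medium keeps the silyl ethers.

Step 20
Reactants: 30 primary alcohol
Product: 31 aldehyde (C1 chain CH2CH2CHO; three silyl ethers in place)
Conditions: Dess–Martin periodinane, NaHCO3, CH2Cl2, rt
Reagents that add atoms: none
Why: Dess–Martin oxidation of the primary alcohol to the aldehyde under buffered conditions.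

Step 21
Reactants: 31 aldehyde
Product: 32 (E)-2-methyl-2-enal (C1 chain CH2CH2CH=C(CH3)CHO; three silyl ethers in place)
Conditions: Ph3P=C(CH3)CHO, toluene, 80 °C
Reagents that add atoms: 2-(triphenylphosphoranylidene)propanal, CC(C=O)=P(c1ccccc1)(c1ccccc1)c1ccccc1
Why: Wittig reaction of a stabilised ylide with the unhindered aliphatic aldehyde should give the (E)-2-methyl-2-enal.

Step 22
Reactants: 33 (S)-citronellal
Product: 35 (S)-3,7-dimethyloct-6-en-1-yne, via alkenyl nonaflate 34 (not isolated)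
Conditions: C4F9SO2F, phosphazene base P2-Et, DMF, −20 °C → rt
Reagents that add atoms: none
Why: One-pot enol nonaflate formation and base-induced elimination converts RCH2CHO into RC≡CH without gain or loss of carbon; the methyl-bearing centre is not acidic and keeps its (S) configuration.

Step 23
Reactants: 35 (S)-3,7-dimethyloct-6-en-1-yne; 32 (E)-2-methyl-2-enal
Product: 38 (R)-bis-allylic alcohol (C1 chain CH2CH2CH=C(CH3)–CH(OH)–CH=CH–CH(CH3)CH2CH2CH=C(CH3)2 with both alkenes E and the methyl centre S; three silyl ethers in place), via alkenylborane 36 (not isolated), via alkenylzinc 37 (not isolated)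
Conditions: Cy2BH (from BH3·SMe2 and cyclohexene), toluene, 0 °C; Et2Zn, −78 °C; (+)-MIB (10 mol %), then 32, −20 → 0 °C
Reagents that add atoms: none
Why: Hydroboration gives the (E)-alkenylborane, boron-to-zinc exchange the alkenylzinc, and the amino alcohol catalyst (+)-MIB, the enantiomer that directs addition to the Re face of the enal, should give the (R)-carbinol (catalyst-controlled alkenylzinc addition).

Step 24
Reactants: 38 (R)-bis-allylic alcohol
Product: 39 acetate of 38
Conditions: Ac2O, pyridine, DMAP (cat.), CH2Cl2, 0 °C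
Reagents that add atoms: acetic anhydride, CC(=O)OC(C)=O
Why: Acetylation of the only free hydroxyl.

Step 25
Reactants: 39 acetate of 38
Product: 40 triol acetate (all three silyl groups removed; ring carries C(CH3)CH2OH in the Z geometry)
Conditions: HF·pyridine, pyridine, THF, 0 °C → rt
Reagents that add atoms: none
Why: Fluoride cleaves the three silyl ethers, and the pyridine buffer keeps the doubly allylic acetate from ionising.

Step 26
Reactants: 40 triol acetate
Product: 41 CNP0259235.1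
Conditions: MnO2, CH2Cl2, rt
Reagents that add atoms: none
Why: MnO2 oxidises only the allylic primary alcohol, so the saturated primary and the tertiary hydroxyls stay and the (Z)-enal should form without isomerisation.

Compound list
1 | (S)-but-3-yn-2-ol | C#C[C@H](C)O | starting material
2 | (S)-triethyl(but-3-yn-2-yloxy)silane | C#C[C@H](C)O[Si](CC)(CC)CC | intermediate
3 | (S)-triethyl{[3-(4,4,5,5-tetramethyl-1,3,2-dioxaborolan-2-yl)but-3-en-2-yl]oxy}silane | C=C(B1OC(C)(C)C(C)(C)O1)[C@H](C)O[Si](CC)(CC)CC | intermediate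
4 | 1-[(3-bromopropoxy)methyl]-4-methoxybenzene | COc1ccc(COCCCBr)cc1 | starting material
5 | ethyl but-2-ynoate | CCOC(=O)C#CC | starting material
6 | {3-[(4-methoxybenzyl)oxy]propyl}magnesium bromide | COc1ccc(COCCC[Mg]Br)cc1 | intermediate
7 | {3-[(4-methoxybenzyl)oxy]propyl}copper | COc1ccc(COCCC[Cu])cc1 | intermediate
8 | ethyl (2Z)-2-cuprio-6-[(4-methoxybenzyl)oxy]-3-methylhex-2-enoate (copper cis to the chain) | CCOC(=O)/C([Cu])=C(\C)CCCOCc1ccc(OC)cc1 | intermediate
9 | ethyl (2Z)-2-iodo-6-[(4-methoxybenzyl)oxy]-3-methylhex-2-enoate | CCOC(=O)/C(I)=C(\C)CCCOCc1ccc(OC)cc1 | intermediate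
10 | ethyl (2E)-6-[(4-methoxybenzyl)oxy]-3-methyl-2-[(3S)-3-(triethylsilyloxy)but-1-en-2-yl]hex-2-enoate | CCOC(=O)/C(C(=C)[C@H](C)O[Si](CC)(CC)CC)=C(\C)CCCOCc1ccc(OC)cc1 | intermediate
11 | (2E)-6-[(4-methoxybenzyl)oxy]-3-methyl-2-[(3S)-3-(triethylsilyloxy)but-1-en-2-yl]hex-2-en-1-ol | OC/C(C(=C)[C@H](C)O[Si](CC)(CC)CC)=C(\C)CCCOCc1ccc(OC)cc1 | intermediate
12 | (2E)-1-bromo-6-[(4-methoxybenzyl)oxy]-3-methyl-2-[(3S)-3-(triethylsilyloxy)but-1-en-2-yl]hex-2-ene | BrC/C(C(=C)[C@H](C)O[Si](CC)(CC)CC)=C(\C)CCCOCc1ccc(OC)cc1 | intermediate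
13 | (R)-4-benzyloxazolidin-2-one | O=C1N[C@H](Cc2ccccc2)CO1 | starting material
14 | (benzyloxy)acetyl chloride | O=C(Cl)COCc1ccccc1 | starting material
15 | (R)-4-benzyl-3-[(benzyloxy)acetyl]oxazolidin-2-one | O=C(COCc1ccccc1)N2C(=O)OC[C@H]2Cc3ccccc3 | intermediate
16 | sodium (Z)-enolate of 15 | [Na+].[O-]/C(=C\OCc1ccccc1)N2C(=O)OC[C@H]2Cc3ccccc3 | intermediate
17 | (4R)-4-benzyl-3-{(2S,4Z)-2-(benzyloxy)-8-[(4-methoxybenzyl)oxy]-5-methyl-4-[(3S)-3-(triethylsilyloxy)but-1-en-2-yl]oct-4-enoyl}oxazolidin-2-one | O=C([C@@H](OCc1ccccc1)C/C(C(=C)[C@H](C)O[Si](CC)(CC)CC)=C(\C)CCCOCc2ccc(OC)cc2)N3C(=O)OC[C@H]3Cc4ccccc4 | intermediate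
18 | (2S,4Z)-2-(benzyloxy)-N-methoxy-8-[(4-methoxybenzyl)oxy]-N,5-dimethyl-4-[(3S)-3-(triethylsilyloxy)but-1-en-2-yl]oct-4-enamide | CON(C)C(=O)[C@@H](OCc1ccccc1)C/C(C(=C)[C@H](C)O[Si](CC)(CC)CC)=C(\C)CCCOCc2ccc(OC)cc2 | intermediate
19 | (4S,6Z)-4-(benzyloxy)-10-[(4-methoxybenzyl)oxy]-2,7-dimethyl-6-[(3S)-3-(triethylsilyloxy)but-1-en-2-yl]deca-1,6-dien-3-one | C=C(C)C(=O)[C@@H](OCc1ccccc1)C/C(C(=C)[C@H](C)O[Si](CC)(CC)CC)=C(\C)CCCOCc2ccc(OC)cc2 | intermediate
20 | (5S,7S,9S)-7-(benzyloxy)-9-{3-[(4-methoxybenzyl)oxy]propyl}-5,9-dimethyl-2-[(1S)-1-(triethylsilyloxy)ethyl]bicyclo[3.3.1]non-1-en-6-one (route locants: C1 S with CH3 syn to the keto bridge, C6 S, C8 S with benzyloxy exo, bridgehead alkene C2=C3) | O=C1[C@@H](OCc2ccccc2)CC3=C([C@H](C)O[Si](CC)(CC)CC)CC[C@@]1(C)[C@@]3(C)CCCOCc4ccc(OC)cc4 | intermediate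
21 | (5S,9S)-9-{3-[(4-methoxybenzyl)oxy]propyl}-5,9-dimethyl-2-[(1S)-1-(triethylsilyloxy)ethyl]bicyclo[3.3.1]non-1-en-6-one | O=C1CCC2=C([C@H](C)O[Si](CC)(CC)CC)CC[C@@]1(C)[C@@]2(C)CCCOCc3ccc(OC)cc3 | intermediate
22 | (5S,9S)-2-[(1S)-1-hydroxyethyl]-9-{3-[(4-methoxybenzyl)oxy]propyl}-5,9-dimethylbicyclo[3.3.1]non-1-en-6-one | O=C1CCC2=C([C@H](C)O)CC[C@@]1(C)[C@@]2(C)CCCOCc3ccc(OC)cc3 | intermediate
23 | (5S,9S)-2-acetyl-9-{3-[(4-methoxybenzyl)oxy]propyl}-5,9-dimethylbicyclo[3.3.1]non-1-en-6-one | O=C1CCC2=C(C(C)=O)CC[C@@]1(C)[C@@]2(C)CCCOCc3ccc(OC)cc3 | intermediate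
24 | (1S,5S,9S)-2-[(Z)-1-{[dimethyl(phenyl)silyl]oxy}ethylidene]-9-{3-[(4-methoxybenzyl)oxy]propyl}-5,9-dimethylbicyclo[3.3.1]nonan-6-one | O=C1CC[C@@H]2/C(=C(/C)O[Si](C)(C)c3ccccc3)CC[C@@]1(C)[C@@]2(C)CCCOCc4ccc(OC)cc4 | intermediate
25 | (Z)-1-[(1S,5S,9S)-9-{3-[(4-methoxybenzyl)oxy]propyl}-5,9-dimethyl-6-oxobicyclo[3.3.1]nonan-2-ylidene]ethyl nonafluorobutane-1-sulfonate (sulfonate oxygen cis to C2, bridgehead H exo) | O=C1CC[C@@H]2/C(=C(/C)OS(=O)(=O)C(F)(F)C(F)(F)C(F)(F)C(F)(F)F)CC[C@@]1(C)[C@@]2(C)CCCOCc3ccc(OC)cc3 | intermediate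
26 | bridged seven-membered lactone of 25: ring B bridged from C2 to C6 by C7H2–C8H2–C9(=O)–O, oxygen on C6 with retention, (Z)-alkenyl nonaflate at C3 | O=C1CC[C@@H]2/C(=C(/C)OS(=O)(=O)C(F)(F)C(F)(F)C(F)(F)C(F)(F)F)CC[C@](C)(O1)[C@@]2(C)CCCOCc3ccc(OC)cc3 | intermediate
27 | bridged lactone methyl (Z)-enoate: as 26 with CO2CH3 in place of the nonaflate (ester carbon cis to C2) | O=C1CC[C@@H]2/C(=C(/C)C(=O)OC)CC[C@](C)(O1)[C@@]2(C)CCCOCc3ccc(OC)cc3 | intermediate
28 | (1S,2S,3R,4Z)-4-(1-hydroxypropan-2-ylidene)-3-(3-hydroxypropyl)-2-{3-[(4-methoxybenzyl)oxy]propyl}-1,2-dimethylcyclohexan-1-ol | COc1ccc(COCCC[C@@]2(C)[C@H](CCCO)/C(=C(/C)CO)CC[C@]2(C)O)cc1 | intermediate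
29 | tris(triethylsilyl) ether of 28 (two primary and the tertiary hydroxyl silylated) | COc1ccc(COCCC[C@@]2(C)[C@H](CCCO[Si](CC)(CC)CC)/C(=C(/C)CO[Si](CC)(CC)CC)CC[C@]2(C)O[Si](CC)(CC)CC)cc1 | intermediate
30 | primary alcohol: 29 without the 4-methoxybenzyl group | OCCC[C@@]1(C)[C@H](CCCO[Si](CC)(CC)CC)/C(=C(/C)CO[Si](CC)(CC)CC)CC[C@]1(C)O[Si](CC)(CC)CC | intermediate
31 | aldehyde: C1 chain CH2CH2CHO, three triethylsilyl ethers | O=CCC[C@@]1(C)[C@H](CCCO[Si](CC)(CC)CC)/C(=C(/C)CO[Si](CC)(CC)CC)CC[C@]1(C)O[Si](CC)(CC)CC | intermediate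
32 | (E)-2-methyl-2-enal: C1 chain CH2CH2CH=C(CH3)CHO, three triethylsilyl ethers | O=C/C(C)=C/CC[C@@]1(C)[C@H](CCCO[Si](CC)(CC)CC)/C(=C(/C)CO[Si](CC)(CC)CC)CC[C@]1(C)O[Si](CC)(CC)CC | intermediate
33 | (S)-citronellal, (3S)-3,7-dimethyloct-6-enal | O=CC[C@@H](C)CCC=C(C)C | starting material
34 | (3S)-3,7-dimethylocta-1,6-dien-1-yl nonafluorobutane-1-sulfonate (E/Z mixture) | FC(F)(F)C(F)(F)C(F)(F)C(F)(F)S(=O)(=O)OC=C[C@@H](C)CCC=C(C)C | intermediate
35 | (S)-3,7-dimethyloct-6-en-1-yne | C#C[C@@H](C)CCC=C(C)C | intermediate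
36 | dicyclohexyl[(1E,3S)-3,7-dimethylocta-1,6-dien-1-yl]borane | C1CCC(CC1)B(/C=C/[C@@H](C)CCC=C(C)C)C2CCCCC2 | intermediate
37 | [(1E,3S)-3,7-dimethylocta-1,6-dien-1-yl](ethyl)zinc | CC[Zn]/C=C/[C@@H](C)CCC=C(C)C | intermediate
38 | (R)-bis-allylic alcohol: side chain (3E,5R,6E,8S)-5-hydroxy-4,8,12-trimethyltrideca-3,6,11-trienyl on C1, three triethylsilyl ethers | O[C@H](/C=C/[C@@H](C)CCC=C(C)C)/C(C)=C/CC[C@@]1(C)[C@H](CCCO[Si](CC)(CC)CC)/C(=C(/C)CO[Si](CC)(CC)CC)CC[C@]1(C)O[Si](CC)(CC)CC | intermediate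
39 | acetate of 38 | CC(=O)O[C@H](/C=C/[C@@H](C)CCC=C(C)C)/C(C)=C/CC[C@@]1(C)[C@H](CCCO[Si](CC)(CC)CC)/C(=C(/C)CO[Si](CC)(CC)CC)CC[C@]1(C)O[Si](CC)(CC)CC | intermediate
40 | triol acetate: 39 without the three silyl groups (ring carries (Z)-C(CH3)CH2OH) | CC(=O)O[C@H](/C=C/[C@@H](C)CCC=C(C)C)/C(C)=C/CC[C@@]1(C)[C@H](CCCO)/C(=C(/C)CO)CC[C@]1(C)O | intermediate
41 | CNP0259235.1, (2Z)-2-{(2R,3S,4S)-3-[(3E,5R,6E,8S)-5-acetoxy-4,8,12-trimethyltrideca-3,6,11-trienyl]-4-hydroxy-2-(3-hydroxypropyl)-3,4-dimethylcyclohexylidene}propanal | CC(=O)O[C@H](/C=C/[C@@H](C)CCC=C(C)C)/C(C)=C/CC[C@@]1(C)[C@H](CCCO)/C(=C(/C)C=O)CC[C@]1(C)O | target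

Total step count: 26. Longest linear sequence: 23 steps (steps 1, 2, 4–6, 8–21 and 23–26, from 1 to 41).

Steps most likely to fail

Step 11 (key step). What may go wrong: under the Lewis acid the benzyloxy group may be ionised or eliminated before ring closure, or its exo and endo placements may differ too little, so that the dienophile adds to both diene faces. Fallback (stereocontrol by separation instead of induction): bromide 12 alkylates the lithium enolate of 3-methylbut-3-en-2-one (LiN(i-Pr)2, THF, −78 °C) to give the benzyloxy-free trienone F1. MeAlCl2 in CH2Cl2 then cyclises F1 to two bicyclic adducts that differ in the sense of the new bicycle relative to the fixed (S)-silyloxyethyl centre, namely 21 and its diastereomer F2, which should be separable by chromatography on silica. The fallback sets out from 12 and comes back to the route at 21.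

Step 14. What may go wrong: hydride transfer to the hindered tetrasubstituted enone may be slow, and in the fluoride stage proton transfer from the C8 methylene to the free enolate may return the saturated methyl ketone or scramble the enolate geometry before O-sulfonylation. Fallback (the formyl carbon is added by Wittig homologation after the bridge has been oxidised): 23 is treated with bis(trimethylsilyl) peroxide and catalytic Me3SiOTf, which should oxidise the saturated bridge ketone in preference to the conjugated one without epoxidising the alkene, to give the lactone enone F3. Ph3P=CHOMe converts the acetyl group into the methyl dienol ether F4. Aqueous oxalic acid protonates the strained bridgehead C2 on its exo face and hydrolyses the oxocarbenium ion to the (Z)-enal lactone F5, the smaller CH(OMe) terminus being the one that sits next to C7 in the reacting conformer. LiAlH4 then reduces lactone and enal to triol 28. The fallback sets out from 23 and comes back at 28.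

Step 23. What may go wrong: enantiofacial control in the alkenyl transfer to the α-branched enal may be incomplete, or ethyl transfer from zinc may compete. Fallback (alkynylation and trans-reduction in place of alkenylation): alkyne 35 is added to enal 32 with Me2Zn and the ProPhenol ligand enantiomer that directs the alkynyl group to the Re face, which gives the propargylic alcohol F6 (same spatial arrangement as 38; the descriptor becomes S because the alkynyl group outranks the alkenyl group). NaAlH2(OCH2CH2OCH3)2 in THF reduces the alkyne of the propargylic alkoxide to the (E)-alkene and gives 38. The fallback sets out from 32 and 35 and comes back at 38.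

Further compounds
F1 | step 11 | (6Z)-10-[(4-methoxybenzyl)oxy]-2,7-dimethyl-6-[(3S)-3-(triethylsilyloxy)but-1-en-2-yl]deca-1,6-dien-3-one | C=C(C)C(=O)CC/C(C(=C)[C@H](C)O[Si](CC)(CC)CC)=C(\C)CCCOCc1ccc(OC)cc1
F2 | step 11 | (5R,9R)-9-{3-[(4-methoxybenzyl)oxy]propyl}-5,9-dimethyl-2-[(1S)-1-(triethylsilyloxy)ethyl]bicyclo[3.3.1]non-1-en-6-one (diastereomer of 21) | O=C1CCC2=C([C@H](C)O[Si](CC)(CC)CC)CC[C@]1(C)[C@]2(C)CCCOCc3ccc(OC)cc3
F3 | step 14 | bridged lactone enone: 23 with oxygen inserted between C9 and C6 | O=C1CCC2=C(C(C)=O)CC[C@](C)(O1)[C@@]2(C)CCCOCc3ccc(OC)cc3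
F4 | step 14 | methyl dienol ether of F3 (C10=CH–OCH3, enol ether as E/Z mixture) | O=C1CCC2=C(C(C)=COC)CC[C@](C)(O1)[C@@]2(C)CCCOCc3ccc(OC)cc3
F5 | step 14 | bridged lactone (Z)-enal (formyl group cis to C2, bridgehead H exo) | O=C1CC[C@@H]2/C(=C(/C)C=O)CC[C@](C)(O1)[C@@]2(C)CCCOCc3ccc(OC)cc3
F6 | step 23 | propargylic alcohol: alkynyl analogue of 38 (C≡C in place of the disubstituted alkene) | O[C@H](C#C[C@@H](C)CCC=C(C)C)/C(C)=C/CC[C@@]1(C)[C@H](CCCO[Si](CC)(CC)CC)/C(=C(/C)CO[Si](CC)(CC)CC)CC[C@]1(C)O[Si](CC)(CC)CC
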